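Time is what I must settle for the east flask. It gets the charge of the south run, and the question is what a reading at 900 s would measure.

common to all: starting material 200 mM
- south: coupling partner 400 mM
- south-east: coupling partner 400 mM; target 100 mM
- north-east: coupling partner 800 mM
- east: coupling partner 400 mM; time 900 s

| run | time / s | [target] / mM |
|---|---|---|
| south run | 6.0 | 6.6 |
| south run | 13 | 12.4 |
| south run | 30 | 28.1 |
| south run | 67 | 46.0 |
| south run | 150 | 62.9 |
| south-east run | 6.0 | 103.2 |
| south-east run | 13 | 105.2 |
| south-east run | 30 | 109.7 |
| south-east run | 67 | 110.0 |
| south-east run | 150 | 103.4 |
| north-east run | 6.0 | 24.3 |
| north-east run | 13 | 45.7 |
| north-east run | 30 | 80.6 |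
| north-east run | 67 | 101.5 |
| north-east run | 150 | 74.9 |

(scatter of a reading: 0.6 mM)

* order of the initial rate in [coupling partner], near the charge of the south run, the rate being that where two percent of its starting material are target
* target in the east run at 900 s, as a share of the starting material charged

- Overall: starting material + coupling partner -> target.
- Constant volume, constant temperature.
- Readings of a species count what is bound in complexes too.
- An order is taken over about fifteen percent of the charge, up and down.

I reckon with what is left, not with what is made. The south-east run differs from the south run by 100 mM of added target. If making goes on alike in both, the gap in c(target) is what remains of that addition. At 150 s the gap reads 40.5 mM, a share left of 40.5%. The logarithm of the inverse share, divided by that time, gives 0.00603 s⁻¹. This is the survival constant λ, a pseudo-first-order loss constant at this c(coupling partner), averaged over those seconds.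

Now I apply it to the east flask, whose first 150 s the south run already shows. Of the 62.9 mM of target standing then, a share of 1.09% outlasts the remaining time at this λ, which is 0.685 mM. But λ was read near the charge of coupling partner, and the overall equation takes one coupling partner per target, so full turnover of the 200 mM of starting material in the east flask brings c(coupling partner) down to 200 mM. If λ goes with c(coupling partner), it stands at half its value there, and held at that lower value for the remaining time it leaves 6.57 mM.

The forecast says 14% (7% to 24%) and an order of 1.95 (1.65 to 2.25). It takes a loss of 0.0055 per second, lower than my λ, and adds: “The fate of the partner during the loss step is uncertain.” Its share means 28.0 mM of target, more than the survivors at either λ. By my reckoning, then, the rest of that amount has to be target made after 150 s, if the forecast holds. So I leave the charge unchanged and keep the late reading, which holds that later target along with the survivors.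

The flask gives 16.6%, from these steps:

    starting material + 2 coupling partner → target + coupling partner (0.1630 L² mol⁻² s⁻¹)
    target + coupling partner → side product (0.01650 L mol⁻¹ s⁻¹)
    2 starting material ⇌ idle substrate dimer, settled at all times (42.10 L mol⁻¹)

That is 33.1 mM of target, inside the forecast's range, and the order is 2.0, with the north-east run at 4.1 times the south run's rate. The forecast would fail if a run showed added target persisting, but the south-east run keeps 40.5% of it. At the lower λ, survivors from 150 s are reckoned at 6.57 mM of the 33.1 mM. On the north-east run, with λ doubled for its doubled partner, the 101.5 mM read at 67 s shrink to 37.3 mM by 150 s, where 74.9 mM is read.

(The earlier runs and the new flask were generated by integration from invented constants.)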